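**Retrosynthetic overview**

- Feature: O1–C8a–C4a–C4 (ring A plus its benzylic carbon) is the hetero-diene of an ortho-quinone methide, and C2–C3 carrying ring B is a donor-substituted styrene, so ring C is a single oxa-[4+2] adduct.
- Disconnections: the 5-OH is unmasked last from the methyl ether beside the C4 carbonyl; the carbonyl comes from a C4 methoxy group left by the cycloaddition; O1–C2 and C3–C4 are cut together to a ring A salicylaldehyde and 2,6-dimethoxystyrene.
- Ring order: rings A and B are bought as arenes (3,4,5-trimethoxyphenol, 2,6-dimethoxybenzaldehyde); ring C is the only ring made, in the cycloaddition that also sets C2.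
- The C4 stereocentre formed alongside is temporary and is erased by oxidation.

Key step: step 5

Assumption: the sense of induction of the chiral acid cannot be predicted with certainty, so the catalyst is used as the enantiomer found to favour the 2S adduct; the configuration at C4 of the adduct is immaterial.

**Route**

Step 1
Reactants: 1 3,4,5-trimethoxyphenol
Product: 2 1,2,3,5-tetramethoxybenzene
Conditions: MeI, K2CO3, acetone, reflux
Reagents that add atoms: iodomethane (CI)
Why: Williamson ether synthesis, in which the phenoxide is the only nucleophilic site and reacts cleanly with iodomethane by SN2.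

Step 2
Reactants: 2 1,2,3,5-tetramethoxybenzene
Product: 4 2,3,4,6-tetramethoxybenzaldehyde, via iminium chloride 3 (not isolated)
Conditions: POCl3, DMF, 0 °C → 70 °C; then ice-water, rt
Reagents that add atoms: N,N-dimethylformamide (CN(C)C=O); water (O)
Why: Vilsmeier–Haack formylation of a tetra-alkoxybenzene is fast, and because the two free ring positions of 2 are related by symmetry only one aldehyde can result once iminium salt 3 is hydrolysed.

Step 3
Reactants: 4 2,3,4,6-tetramethoxybenzaldehyde
Product: 6 2-hydroxy-3,4,6-trimethoxybenzaldehyde, via aryloxydichloroborane 5 (not isolated)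
Conditions: BCl3 (1.1 equiv), CH2Cl2, −78 °C → 0 °C; then H2O
Reagents that add atoms: none
Why: Chelation-controlled Lewis-acid O-demethylation ortho to a carbonyl group, in which BCl3 bound to the formyl oxygen cleaves a neighbouring methyl ether through a six-membered chelate; of the two ortho ethers the one at C2 is also flanked by the 3-methoxy group, is twisted out of the ring plane and is therefore the more basic and more strained one (the usual preference in polymethoxyaryl carbonyl compounds), while the deactivated chelate 5 resists a second cleavage.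

Step 4
Reactants: 7 2,6-dimethoxybenzaldehyde
Product: 8 2,6-dimethoxystyrene (2-ethenyl-1,3-dimethoxybenzene)
Conditions: Ph3PCH3Br, KOtBu, THF, 0 °C → rt
Reagents that add atoms: methyltriphenylphosphonium bromide (C[P+](c1ccccc1)(c1ccccc1)c1ccccc1.[Br-])
Why: Wittig methylenation of a non-enolisable aldehyde by the unstabilised ylide is reliable even with two ortho substituents and is driven by formation of Ph3P=O.

Step 5
Reactants: 6 2-hydroxy-3,4,6-trimethoxybenzaldehyde; 8 2,6-dimethoxystyrene; 9 trimethyl orthoformate
Product: 12 (2S,4S)-2-(2,6-dimethoxyphenyl)-4,5,7,8-tetramethoxychroman, via dimethyl acetal 10 (not isolated), via O-methyl ortho-quinone methide 11 (not isolated)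
Conditions: 6, 9 (1.3 equiv), 3,3'-bis(2,4,6-triisopropylphenyl)-H8-BINOL N-triflyl phosphoramide (5 mol %; enantiomer chosen for the 2S adduct), 5 Å molecular sieves, toluene, rt; then −40 °C, 8 (2 equiv) added slowly; Et3N quench at −40 °C
Reagents that add atoms: trimethyl orthoformate (COC(OC)OC)
Why: Proposed new method: the chiral acid first catalyses acetalisation of 6 by 9 to 10 and then ionises 10 by loss of methanol to the O-methyl oxocarbenium ion, that is O-protonated quinone methide 11, which stays hydrogen-bonded through its phenolic OH to the phosphoramide anion; the unsubstituted alkene carbon of 8 attacks the methide carbon (C3–C4) while the benzylic carbon, whose developing positive charge is stabilised by the two ortho methoxy groups of ring B, is captured by the phenol oxygen (O1–C2) as the proton returns to the anion. The closest known reactions are the racemic acid-catalysed three-component union of salicylaldehydes, trimethyl orthoformate and styrenes to 4-methoxy-2-arylchromans and the chiral-phosphoric-acid-catalysed [4+2] cycloaddition of ortho-quinone methides from ortho-hydroxybenzyl alcohols with styrenes; what is new is enantiocontrol in the acetal-derived 4-alkoxy series. Ring C is closed by an intermolecular inverse-electron-demand oxa-[4+2] cycloaddition (hetero-diene O1–C8a–C4a–C4 plus C2=C3), concerted but asynchronous, which in the stepwise limit is a six-membered ring closure of the phenol oxygen onto the benzylic cation. C2 is set by the chiral anion, which sits on O1 and shields one face of the cation so that the styrene adds to the open face in an endo orientation (ring B stacked on the electron-poor ring A), and C4 follows from the E geometry of 11 and the same endo approach (2,4-cis) but is of no consequence because it is oxidised in step 7. The step needs regioselectivity (CH2 to C4, secured by the polarity of the styrene and the ortho-methoxy stabilisation of the C2 cation), enantioselectivity at C2 (tight ion pair, low temperature, non-polar solvent) and chemoselectivity over styrene oligomerisation and Friedel–Crafts arylation (slow addition of 8, low acid loading, cold amine quench).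

Step 6
Reactants: 12 (2S,4S)-2-(2,6-dimethoxyphenyl)-4,5,7,8-tetramethoxychroman
Product: 13 (2S,4RS)-2-(2,6-dimethoxyphenyl)-5,7,8-trimethoxychroman-4-ol
Conditions: TsOH·H2O (10 mol %), THF–H2O (3:1), high dilution, 0 °C → rt; NaHCO3 quench
Reagents that add atoms: water (O)
Why: Acid-catalysed SN1 solvolysis (ether-to-alcohol exchange) at C4, where the cation is stabilised by O1 and by the 5- and 7-methoxy groups and forms at an acidity at which the much less basic aryl ether O1–C2 is not ionised; water in large excess captures it, and the C4 epimer mixture is acceptable because C4 becomes a carbonyl carbon.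

Step 7
Reactants: 13 (2S,4RS)-2-(2,6-dimethoxyphenyl)-5,7,8-trimethoxychroman-4-ol
Product: 14 (2S)-2-(2,6-dimethoxyphenyl)-5,7,8-trimethoxychroman-4-one
Conditions: Dess–Martin periodinane, NaHCO3, CH2Cl2, 0 °C → rt
Reagents that add atoms: none
Why: Dess–Martin oxidation of a secondary benzylic alcohol runs under buffered, near-neutral conditions that neither re-ionise C4 nor open ring C, both C4 epimers converge on one ketone, and C2, which is β to the new carbonyl, is not touched.

Step 8
Reactants: 14 (2S)-2-(2,6-dimethoxyphenyl)-5,7,8-trimethoxychroman-4-one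
Product: 16 (2S)-2-(2,6-dimethoxyphenyl)-5-hydroxy-7,8-dimethoxychroman-4-one, via boron chelate 15 (not isolated)
Conditions: BCl3 (1.5 equiv), CH2Cl2, −78 °C → −20 °C; then H2O, 0 °C
Reagents that add atoms: none
Why: Chelation-directed Lewis-acid O-demethylation peri to a carbonyl, in which BCl3 held on the C4 carbonyl oxygen can reach only the 5-methoxy group (six-membered chelate 15), so the 7-, 8-, 2'- and 6'-methyl ethers survive at low temperature, and the cold, base-free reaction and work-up avoid the enolisation and ring opening by which a flavanone would lose its C2 configuration.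

**Compound list**

1 | 3,4,5-trimethoxyphenol | COc1cc(O)cc(OC)c1OC | starting material
2 | 1,2,3,5-tetramethoxybenzene | COc1cc(OC)c(OC)c(OC)c1 | intermediate
3 | N,N-dimethyl-1-(2,3,4,6-tetramethoxyphenyl)methaniminium chloride (not isolated) | COc1cc(OC)c(C=[N+](C)C)c(OC)c1OC.[Cl-] | intermediate
4 | 2,3,4,6-tetramethoxybenzaldehyde | COc1cc(OC)c(C=O)c(OC)c1OC | intermediate
5 | dichloro(2-formyl-3,5,6-trimethoxyphenoxy)borane, chelated to the formyl oxygen (not isolated) | COc1cc(OC)c(C=O)c(OB(Cl)Cl)c1OC | intermediate
6 | 2-hydroxy-3,4,6-trimethoxybenzaldehyde | COc1cc(OC)c(C=O)c(O)c1OC | intermediate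
7 | 2,6-dimethoxybenzaldehyde | COc1cccc(OC)c1C=O | starting material
8 | 2,6-dimethoxystyrene | C=Cc1c(OC)cccc1OC | intermediate
9 | trimethyl orthoformate | COC(OC)OC | starting material
10 | 2-(dimethoxymethyl)-3,5,6-trimethoxyphenol (not isolated) | COc1cc(OC)c(C(OC)OC)c(O)c1OC | intermediate
11 | (E)-6-(methoxymethylidene)-2,3,5-trimethoxycyclohexa-2,4-dien-1-one, reacting as its O-protonated ion pair with the catalyst anion; drawn E, the geometry is mobile in the protonated form (not isolated) | CO/C=C1/C(=O)C(OC)=C(OC)C=C1OC | intermediate
12 | (2S,4S)-2-(2,6-dimethoxyphenyl)-4,5,7,8-tetramethoxychroman (2,4-cis) | COc1cc(OC)c2c(c1OC)O[C@H](c1c(OC)cccc1OC)C[C@@H]2OC | intermediate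
13 | (2S,4RS)-2-(2,6-dimethoxyphenyl)-5,7,8-trimethoxychroman-4-ol (both C4 epimers) | COc1cc(OC)c2c(c1OC)O[C@H](c1c(OC)cccc1OC)CC2O | intermediate
14 | (2S)-2-(2,6-dimethoxyphenyl)-5,7,8-trimethoxychroman-4-one | COc1cc(OC)c2c(c1OC)O[C@H](c1c(OC)cccc1OC)CC2=O | intermediate
15 | (2S)-5-(dichloroboryloxy)-2-(2,6-dimethoxyphenyl)-7,8-dimethoxychroman-4-one, chelated to the C4 carbonyl oxygen (not isolated) | COc1cc(OB(Cl)Cl)c2c(c1OC)O[C@H](c1c(OC)cccc1OC)CC2=O | intermediate
16 | (2S)-5-hydroxy-7,8,2',6'-tetramethoxyflavanone | COc1cc(O)c2c(c1OC)O[C@H](c1c(OC)cccc1OC)CC2=O | target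

**Step count**

Total: 8 steps. Longest linear sequence: 7 steps (steps 1, 2, 3, 5, 6, 7, 8); step 4 is a one-step side branch.

**Steps most likely to fail**

1. Step 5 (proposed new method).
   - What may go wrong: insufficient facial discrimination in the ion pair; erosion of the C2 configuration through reversible acid-induced heterolysis of the O1–C2 benzylic ether; diversion of the cation into Friedel–Crafts arylation of ring B or of a second ring A; cationic oligomerisation of the styrene.
   - Fallback, known chemistry only, setting out from 2 and 7 and coming back at 14: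
     - Friedel–Crafts acetylation of 2 (AcCl, AlCl3, CH2Cl2, 0 °C → rt), followed in the same pot by AlCl3-mediated cleavage of the flanked ortho-methoxy group, should give 2-hydroxy-3,4,6-trimethoxyacetophenone F1.
     - Claisen–Schmidt condensation of F1 with 7 (KOH, EtOH, rt) should give (E)-3-(2,6-dimethoxyphenyl)-1-(2-hydroxy-3,4,6-trimethoxyphenyl)prop-2-en-1-one F2.
     - Oxa-Michael ring closure (NaOAc, EtOH, reflux) should give racemic 2-(2,6-dimethoxyphenyl)-5,7,8-trimethoxychroman-4-one F3.
     - Kinetic resolution by asymmetric transfer hydrogenation (RuCl(p-cymene)[(R,R)-TsDPEN], HCO2H–Et3N, EtOAc, rt, stopped near half conversion) is expected on the usual model to reduce the 2R ketone to (2R,4R)-2-(2,6-dimethoxyphenyl)-5,7,8-trimethoxychroman-4-ol F4 and to leave (S)-14, which is separated by chromatography and enters step 8.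

2. Step 6.
   - What may go wrong: partition of the C4 cation toward proton loss from C3 (flav-3-ene formation) or toward arylation of a second molecule instead of capture by water; slow heterolysis at C2 on prolonged exposure to acid.
   - Fallback, setting out from 12 and coming back at 14: the solvolysis is replaced by an oxidative cleavage of the benzylic methyl ether with DDQ (1.5 equiv, CH2Cl2–pH 7 phosphate buffer 10:1, 0 °C → rt). Hydride abstraction from C4 should give the 4-methoxy oxocarbenium ion, which adds water and collapses to ketone 14 and methanol. No free C4 alcohol and no acid are involved, and step 7 is skipped. This fallback makes no new compound (F0).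

3. Step 8.
   - What may go wrong: loss of the C2 configuration by Lewis-acid-promoted opening of ring C (enolisation toward C3 with expulsion of the O1 phenoxide, or heterolysis of O1–C2 assisted by ring B) and reclosure; further cleavage of the 8-methoxy group.
   - Fallback, setting out from 4 and coming back at 16: the 5-oxygen is carried as a benzyl ether that is removed by hydrogenolysis.
     - Excess BCl3 (3 equiv, CH2Cl2, 0 °C → rt) should cleave both ortho methyl ethers of 4 to 2,6-dihydroxy-3,4-dimethoxybenzaldehyde F5.
     - Benzyl bromide (1.0 equiv, K2CO3, acetone, rt) should alkylate the less hindered 6-OH, the 2-OH being flanked on both sides and hydrogen-bonded, to give 6-(benzyloxy)-2-hydroxy-3,4-dimethoxybenzaldehyde F6.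
     - The conditions of step 5 with 8 and 9 should give (2S,4S)-5-(benzyloxy)-2-(2,6-dimethoxyphenyl)-4,7,8-trimethoxychroman F7.
     - The conditions of step 6 should give (2S,4RS)-5-(benzyloxy)-2-(2,6-dimethoxyphenyl)-7,8-dimethoxychroman-4-ol F8.
     - The conditions of step 7 should give (2S)-5-(benzyloxy)-2-(2,6-dimethoxyphenyl)-7,8-dimethoxychroman-4-one F9.
     - Hydrogenolysis (H2, Pd/C, EtOAc, rt) should then free the 5-OH under neutral conditions and give 16.

**Further compounds**

F1 | step 5 | 2-hydroxy-3,4,6-trimethoxyacetophenone | CC(=O)c1c(O)c(OC)c(OC)cc1OC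
F2 | step 5 | (E)-3-(2,6-dimethoxyphenyl)-1-(2-hydroxy-3,4,6-trimethoxyphenyl)prop-2-en-1-one | COc1cc(OC)c(C(=O)/C=C/c2c(OC)cccc2OC)c(O)c1OC
F3 | step 5 | racemic 2-(2,6-dimethoxyphenyl)-5,7,8-trimethoxychroman-4-one | COc1cc(OC)c2c(c1OC)OC(c1c(OC)cccc1OC)CC2=O
F4 | step 5 | (2R,4R)-2-(2,6-dimethoxyphenyl)-5,7,8-trimethoxychroman-4-ol | COc1cc(OC)c2c(c1OC)O[C@@H](c1c(OC)cccc1OC)C[C@H]2O
F0 | step 6 | none | none
F5 | step 8 | 2,6-dihydroxy-3,4-dimethoxybenzaldehyde | COc1cc(O)c(C=O)c(O)c1OC
F6 | step 8 | 6-(benzyloxy)-2-hydroxy-3,4-dimethoxybenzaldehyde | COc1cc(OCc2ccccc2)c(C=O)c(O)c1OC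
F7 | step 8 | (2S,4S)-5-(benzyloxy)-2-(2,6-dimethoxyphenyl)-4,7,8-trimethoxychroman | COc1cc(OCc3ccccc3)c2c(c1OC)O[C@H](c1c(OC)cccc1OC)C[C@@H]2OC
F8 | step 8 | (2S,4RS)-5-(benzyloxy)-2-(2,6-dimethoxyphenyl)-7,8-dimethoxychroman-4-ol | COc1cc(OCc3ccccc3)c2c(c1OC)O[C@H](c1c(OC)cccc1OC)CC2O
F9 | step 8 | (2S)-5-(benzyloxy)-2-(2,6-dimethoxyphenyl)-7,8-dimethoxychroman-4-one | COc1cc(OCc3ccccc3)c2c(c1OC)O[C@H](c1c(OC)cccc1OC)CC2=O
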